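Chain atoms are numbered from the ester carbon (C1) to the benzylic CH2 (C5). Everything rests on cutting C4–C5, the bond between the ketone carbon and the CH2 on the prenylated phenol ring, at the acyl level. C4 is flanked by C3–H, benzylic to the 4-hydroxyphenyl ring, α to the carbonyl and β to the C2 hydroxyl, so the anti C2/C3 array is set first by a catalytic asymmetric glyoxylate Mukaiyama aldol that delivers C4 as an S-ethyl thioester. The key Fukuyama coupling joins this thioester to a benzylic zinc chloride made in the same flask, forming the ketone under neutral conditions that spare C3–H, the free C2–OH and the methyl ester. Desilylation ends the route.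

Key step: step 9

Assumption: the (R,R)-Bn-box·Sn(OTf)2 catalyst is taken to give the (2R,3S) anti adduct; the anti sense is inherent to this catalyst class, and if the absolute sense proves opposite the (S,S)-ligand is used with no other change.
Remark: methyl glyoxylate (6) is used freshly distilled from its commercial hemiacetal or oligomer over P2O5.

Step 1
Reactants: 1 4-hydroxyphenylacetic acid
Product: 3 [4-(tert-butyldimethylsilyloxy)phenyl]acetic acid, via bis-silylated acid 2 (not isolated)
Conditions: TBSCl (2.3 equiv), imidazole, DMF, rt; then AcOH–THF–H2O, rt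
Reagents that add atoms: tert-butyldimethylsilyl chloride, CC(C)(C)[Si](C)(C)Cl
Why: Standard silylation of both acidic OH groups followed by selective solvolysis of the much more labile silyl ester should leave only the phenolic silyl ether, which masks the phenol against the base and Lewis acids that follow.

Step 2
Reactants: 3 [4-(tert-butyldimethylsilyloxy)phenyl]acetic acid
Product: 4 S-ethyl [4-(tert-butyldimethylsilyloxy)phenyl]ethanethioate
Conditions: EtSH, DCC, DMAP (cat.), CH2Cl2, 0 °C → rt
Reagents that add atoms: ethanethiol, CCS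
Why: Steglich-type thioesterification should give the S-ethyl thioester, which serves first as the aldol donor precursor and later as the acyl donor for palladium.

Step 3
Reactants: 4 S-ethyl [4-(tert-butyldimethylsilyloxy)phenyl]ethanethioate
Product: 5 (Z)-tert-butyl{4-[2-(ethylsulfanyl)-2-(trimethylsilyloxy)ethenyl]phenoxy}dimethylsilane (ketene S,O-acetal)
Conditions: LDA, TMSCl, THF, −78 °C → rt; non-aqueous work-up, used crude
Reagents that add atoms: chlorotrimethylsilane, C[Si](C)(C)Cl
Why: Kinetic deprotonation of the acidic benzylic thioester position and O-silylation of the enolate should give the silyl ketene acetal for a Mukaiyama aldol, whose open transition state is expected to make the exact E/Z ratio uncritical.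

Step 4
Reactants: 5 silyl ketene S,O-acetal; 6 methyl glyoxylate
Product: 8 methyl (2R,3S)-3-[4-(tert-butyldimethylsilyloxy)phenyl]-4-(ethylsulfanyl)-2-hydroxy-4-oxobutanoate, via trimethylsilyl ether 7 (not isolated)
Conditions: Sn(OTf)2 (10 mol %), (R,R)-Bn-box (11 mol %), CH2Cl2, −78 °C; then 1 N HCl, THF, rt
Reagents that add atoms: none
Why: In this catalytic enantioselective Mukaiyama aldol the Sn(II)–bis(oxazoline) complex binds the glyoxylate in bidentate fashion, so the catalyst should select the aldehyde face that sets C2 (R), the anti-selective open transition state should set C3 (S), and the thioester emerges ready for coupling.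

Step 5
Reactants: 9 4-hydroxybenzaldehyde; 10 prenyl bromide (1-bromo-3-methylbut-2-ene)
Product: 11 4-hydroxy-3-(3-methylbut-2-en-1-yl)benzaldehyde
Conditions: KOH (10 % aq.), rt
Reagents that add atoms: none
Why: ortho-C-Alkylation of the phenoxide in water, where the solvated oxygen is a poor nucleophile and the para position is blocked by the formyl group, should install the prenyl group next to the phenol oxygen in one operation.

Step 6
Reactants: 11 4-hydroxy-3-(3-methylbut-2-en-1-yl)benzaldehyde
Product: 12 4-(tert-butyldimethylsilyloxy)-3-(3-methylbut-2-en-1-yl)benzaldehyde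
Conditions: TBSCl, imidazole, DMF, rt
Reagents that add atoms: tert-butyldimethylsilyl chloride, CC(C)(C)[Si](C)(C)Cl
Why: Silylation of the phenol prevents quinone-methide formation from the later para-hydroxybenzylic chloride and removes the acidic proton before the organozinc stage.

Step 7
Reactants: 12 4-(tert-butyldimethylsilyloxy)-3-(3-methylbut-2-en-1-yl)benzaldehyde
Product: 13 [4-(tert-butyldimethylsilyloxy)-3-(3-methylbut-2-en-1-yl)phenyl]methanol
Conditions: NaBH4, MeOH, 0 °C
Reagents that add atoms: none
Why: Borohydride reduction is chemoselective for the aldehyde and should leave the trisubstituted alkene and the aryl silyl ether untouched.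

Step 8
Reactants: 13 [4-(tert-butyldimethylsilyloxy)-3-(3-methylbut-2-en-1-yl)phenyl]methanol
Product: 14 tert-butyl[4-(chloromethyl)-2-(3-methylbut-2-en-1-yl)phenoxy]dimethylsilane
Conditions: NCS, Me2S, CH2Cl2, −20 → 0 °C; used without chromatography
Reagents that add atoms: N-chlorosuccinimide, O=C1CCC(=O)N1Cl
Why: Corey–Kim chlorination converts the benzylic alcohol through its alkoxysulfonium salt into the chloride under neutral conditions, so no HCl is available to add to the prenyl alkene or cleave the silyl ether.

Step 9
Reactants: 14 tert-butyl[4-(chloromethyl)-2-(3-methylbut-2-en-1-yl)phenoxy]dimethylsilane; 8 methyl (2R,3S)-3-[4-(tert-butyldimethylsilyloxy)phenyl]-4-(ethylsulfanyl)-2-hydroxy-4-oxobutanoate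
Product: 16 methyl (2R,3S)-3-[4-(tert-butyldimethylsilyloxy)phenyl]-5-[4-(tert-butyldimethylsilyloxy)-3-(3-methylbut-2-en-1-yl)phenyl]-2-hydroxy-4-oxopentanoate, via benzylic zinc chloride 15 (not isolated)
Conditions: 14, Zn dust, LiCl, THF, 25 °C; then 8, PdCl2(PPh3)2 (5 mol %), toluene–THF, rt (about 2.2 equiv of 15)
Reagents that add atoms: zinc, [Zn] (held only in the intermediate 15; none of its atoms remain in 16)
Why: LiCl-assisted insertion of zinc into the benzylic C–Cl bond of 14 makes C5 a soft carbon nucleophile (15); Pd(0) then adds oxidatively into the C4–S bond of 8, the benzyl group is transferred from zinc to the acyl–palladium species, and reductive elimination forms C4–C5 and releases the ketone. This is a Fukuyama coupling, the thioester counterpart of Negishi acylation. No ring is closed and no stereocentre is created, so the only stereochemical demand is that C2 (R) and C3 (S), set in step 4, pass through unchanged. The selectivity needed is acyl transfer at C4 only, without attack on the C1 methyl ester or the product ketone and without deprotonation at C3–H or retro-aldol across C2–C3; it is secured because only the C–S bond is activated by palladium, benzylic zinc halides do not add to esters or hindered ketones at room temperature, and the medium stays neutral and only weakly basic. The free C2–OH is expected to be tolerated, at worst as its zinc alkoxide (hence the excess of 15), and the aryl silyl ethers and the prenyl alkene are spectators.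

Step 10
Reactants: 16 bis-silyl ether of the target
Product: 17 methyl (2R,3S)-2-hydroxy-3-(4-hydroxyphenyl)-5-[4-hydroxy-3-(3-methylbut-2-en-1-yl)phenyl]-4-oxopentanoate
Conditions: KHF2, MeOH, rt
Reagents that add atoms: none
Why: Bifluoride in methanol cleaves aryl silyl ethers selectively under slightly acidic, base-free conditions, so both phenols should be released without epimerisation at C3, retro-aldol cleavage or ester exchange.

Compound list
1 | 4-hydroxyphenylacetic acid | OC(=O)Cc1ccc(O)cc1 | starting material
2 | tert-butyldimethylsilyl [4-(tert-butyldimethylsilyloxy)phenyl]acetate | CC(C)(C)[Si](C)(C)OC(=O)Cc1ccc(O[Si](C)(C)C(C)(C)C)cc1 | intermediate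
3 | [4-(tert-butyldimethylsilyloxy)phenyl]acetic acid | OC(=O)Cc1ccc(O[Si](C)(C)C(C)(C)C)cc1 | intermediate
4 | S-ethyl [4-(tert-butyldimethylsilyloxy)phenyl]ethanethioate | CCSC(=O)Cc1ccc(O[Si](C)(C)C(C)(C)C)cc1 | intermediate
5 | (Z)-tert-butyl{4-[2-(ethylsulfanyl)-2-(trimethylsilyloxy)ethenyl]phenoxy}dimethylsilane (SEt cis to aryl) | CCS/C(O[Si](C)(C)C)=C\c1ccc(O[Si](C)(C)C(C)(C)C)cc1 | intermediate
6 | methyl glyoxylate | COC(=O)C=O | starting material
7 | methyl (2R,3S)-3-[4-(tert-butyldimethylsilyloxy)phenyl]-4-(ethylsulfanyl)-4-oxo-2-(trimethylsilyloxy)butanoate | COC(=O)[C@H](O[Si](C)(C)C)[C@@H](C(=O)SCC)c1ccc(O[Si](C)(C)C(C)(C)C)cc1 | intermediate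
8 | methyl (2R,3S)-3-[4-(tert-butyldimethylsilyloxy)phenyl]-4-(ethylsulfanyl)-2-hydroxy-4-oxobutanoate | COC(=O)[C@H](O)[C@@H](C(=O)SCC)c1ccc(O[Si](C)(C)C(C)(C)C)cc1 | intermediate
9 | 4-hydroxybenzaldehyde | O=Cc1ccc(O)cc1 | starting material
10 | prenyl bromide (1-bromo-3-methylbut-2-ene) | CC(C)=CCBr | starting material
11 | 4-hydroxy-3-(3-methylbut-2-en-1-yl)benzaldehyde | O=Cc1ccc(O)c(CC=C(C)C)c1 | intermediate
12 | 4-(tert-butyldimethylsilyloxy)-3-(3-methylbut-2-en-1-yl)benzaldehyde | O=Cc1ccc(O[Si](C)(C)C(C)(C)C)c(CC=C(C)C)c1 | intermediate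
13 | [4-(tert-butyldimethylsilyloxy)-3-(3-methylbut-2-en-1-yl)phenyl]methanol | OCc1ccc(O[Si](C)(C)C(C)(C)C)c(CC=C(C)C)c1 | intermediate
14 | tert-butyl[4-(chloromethyl)-2-(3-methylbut-2-en-1-yl)phenoxy]dimethylsilane | ClCc1ccc(O[Si](C)(C)C(C)(C)C)c(CC=C(C)C)c1 | intermediate
15 | [4-(tert-butyldimethylsilyloxy)-3-(3-methylbut-2-en-1-yl)benzyl]zinc chloride (LiCl complex in THF) | Cl[Zn]Cc1ccc(O[Si](C)(C)C(C)(C)C)c(CC=C(C)C)c1 | intermediate
16 | methyl (2R,3S)-3-[4-(tert-butyldimethylsilyloxy)phenyl]-5-[4-(tert-butyldimethylsilyloxy)-3-(3-methylbut-2-en-1-yl)phenyl]-2-hydroxy-4-oxopentanoate | COC(=O)[C@H](O)[C@@H](C(=O)Cc1ccc(O[Si](C)(C)C(C)(C)C)c(CC=C(C)C)c1)c1ccc(O[Si](C)(C)C(C)(C)C)cc1 | intermediate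
17 | methyl (2R,3S)-2-hydroxy-3-(4-hydroxyphenyl)-5-[4-hydroxy-3-(3-methylbut-2-en-1-yl)phenyl]-4-oxopentanoate | COC(=O)[C@H](O)[C@@H](C(=O)Cc1ccc(O)c(CC=C(C)C)c1)c1ccc(O)cc1 | target

Total step count: 10.
Longest linear sequence: 6 steps (steps 1–4, 9, 10; the other branch, steps 5–8, 9, 10, is equally long).

Steps most likely to fail

1. Step 9. The zinc reagent may be consumed by protonolysis at the free C2–OH or by Wurtz-type homocoupling. If transmetalation is slow, the acyl–palladium intermediate may also enolise at C3 or lose CO. The fallback makes C4–C5 by carbonyl addition at the aldehyde oxidation level and then oxidises; it sets out from 8 (with 15 made from 14 as before) and comes back to the route at 17. The C2 hydroxyl of 8 is silylated (TESOTf, 2,6-lutidine, CH2Cl2, −78 °C) to give methyl (2R,3S)-3-[4-(tert-butyldimethylsilyloxy)phenyl]-4-(ethylsulfanyl)-4-oxo-2-(triethylsilyloxy)butanoate F1. Fukuyama reduction (Et3SiH, Pd/C, acetone, rt) should give the aldehyde methyl (2R,3S)-3-[4-(tert-butyldimethylsilyloxy)phenyl]-4-oxo-2-(triethylsilyloxy)butanoate F2. Addition of 15 to the formyl group (THF, 0 °C) should give the C4 carbinol (both C4 epimers) of the silylated skeleton F3, which Dess–Martin periodinane (NaHCO3, CH2Cl2, rt) should oxidise to the 2-O-triethylsilyl ether of 16 F4. TBAF buffered with AcOH (THF, 0 °C) then removes all three silyl groups to give 17.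

2. Step 4. With an aryl-conjugated, less nucleophilic ketene acetal the anti/syn ratio or the enantiofacial selectivity may be poor, the absolute sense may be wrong, or slow silyl transfer may stall turnover. The fallback replaces catalyst control by auxiliary control; it sets out from 3 and comes back at 7, and so at 8. N-Acylation of (R)-4-benzyloxazolidin-2-one with 3 (DCC, DMAP cat., CH2Cl2) gives (R)-4-benzyl-3-{[4-(tert-butyldimethylsilyloxy)phenyl]acetyl}oxazolidin-2-one F5. A magnesium-halide-catalysed anti-aldol with 6 (MgCl2 cat., Et3N, TMSCl, EtOAc, rt) should give the O-trimethylsilyl anti-aldol imide F6. The glyoxylate is expected to attack the chelated Z-enolate on the face away from the benzyl group, the same face as in alkylations of this auxiliary, which is why the (R)-auxiliary is chosen for 3S. LiSEt (THF, 0 °C) then exchanges the auxiliary for the ethyl thioester to give 7, which the acidic work-up of step 4 converts into 8.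

3. Step 5. O-Alkylation and double alkylation of the ambident phenoxide may outrun mono-ortho-C-alkylation. The fallback delivers the prenyl group by a sigmatropic shift; it sets out from 9 and comes back at 11. Pd-catalysed O-alkylation of 9 with isobutyl 2-methylbut-3-en-2-yl carbonate (Pd(PPh3)4, THF, 0 °C → rt) should give the tertiary allyl ether 4-[(2-methylbut-3-en-2-yl)oxy]benzaldehyde F7. Aromatic Claisen rearrangement (N,N-diethylaniline, about 140 °C) then moves the allyl unit to the ortho carbon with allylic transposition and gives 11 after tautomerisation.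

Further compounds
F1 | step 9 | methyl (2R,3S)-3-[4-(tert-butyldimethylsilyloxy)phenyl]-4-(ethylsulfanyl)-4-oxo-2-(triethylsilyloxy)butanoate | COC(=O)[C@H](O[Si](CC)(CC)CC)[C@@H](C(=O)SCC)c1ccc(O[Si](C)(C)C(C)(C)C)cc1
F2 | step 9 | methyl (2R,3S)-3-[4-(tert-butyldimethylsilyloxy)phenyl]-4-oxo-2-(triethylsilyloxy)butanoate | COC(=O)[C@H](O[Si](CC)(CC)CC)[C@@H](C=O)c1ccc(O[Si](C)(C)C(C)(C)C)cc1
F3 | step 9 | methyl (2R,3R,4RS)-3-[4-(tert-butyldimethylsilyloxy)phenyl]-5-[4-(tert-butyldimethylsilyloxy)-3-(3-methylbut-2-en-1-yl)phenyl]-4-hydroxy-2-(triethylsilyloxy)pentanoate (C3 spatially as in 16; descriptor changed by priority only) | COC(=O)[C@H](O[Si](CC)(CC)CC)[C@@H](C(O)Cc1ccc(O[Si](C)(C)C(C)(C)C)c(CC=C(C)C)c1)c1ccc(O[Si](C)(C)C(C)(C)C)cc1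
F4 | step 9 | methyl (2R,3S)-3-[4-(tert-butyldimethylsilyloxy)phenyl]-5-[4-(tert-butyldimethylsilyloxy)-3-(3-methylbut-2-en-1-yl)phenyl]-4-oxo-2-(triethylsilyloxy)pentanoate | COC(=O)[C@H](O[Si](CC)(CC)CC)[C@@H](C(=O)Cc1ccc(O[Si](C)(C)C(C)(C)C)c(CC=C(C)C)c1)c1ccc(O[Si](C)(C)C(C)(C)C)cc1
F5 | step 4 | (R)-4-benzyl-3-{[4-(tert-butyldimethylsilyloxy)phenyl]acetyl}oxazolidin-2-one | O=C(Cc1ccc(O[Si](C)(C)C(C)(C)C)cc1)N1[C@H](Cc2ccccc2)COC1=O
F6 | step 4 | methyl (2R,3S)-4-[(4R)-4-benzyl-2-oxooxazolidin-3-yl]-3-[4-(tert-butyldimethylsilyloxy)phenyl]-4-oxo-2-(trimethylsilyloxy)butanoate | COC(=O)[C@H](O[Si](C)(C)C)[C@@H](C(=O)N1[C@H](Cc2ccccc2)COC1=O)c1ccc(O[Si](C)(C)C(C)(C)C)cc1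
F7 | step 5 | 4-[(2-methylbut-3-en-2-yl)oxy]benzaldehyde | O=Cc1ccc(OC(C)(C)C=C)cc1
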